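**Retrosynthetic overview**
1. Target ⇐ fluoride cleavage of a C11 2‑(trimethylsilyl)ethyl ester; C12‑CHO ⇐ SeO2 oxidation of the C8 methyl; C6 ester ⇐ Yamaguchi acylation with octatrienoic acid (sorbaldehyde + malonic acid).
2. 6β‑OH ⇐ Luche reduction of a 6‑oxo‑7‑en‑9α‑ol ⇐ singlet‑oxygen [4+2]/Kornblum–DeLaMare on a 6,8‑dien‑11‑oate ⇐ carbonylation of the dienyl triflate of an 11‑nor‑drim‑7‑en‑9‑one.
3. Ring B (key step) ⇐ α‑ketol (acyloin) ring expansion, 5→6, of a 1‑acetyl‑1‑hydroxy‑trans‑hydrindane, then dehydration.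
4. Ring A and the cyclopentane ⇐ enantioselective proton‑initiated, alkyne‑terminated cyclization of an (E)‑dienyne.
5. Dienyne ⇐ Negishi coupling of an (E)‑vinyl iodide (carboalumination of an enyne) with pent‑3‑ynylzinc. Ring order: A, then cyclopentane (same step), then B by ring expansion.

Assumption: ring compounds are described with drimane numbering (C11 on C9, C12 on C8; β = face of the C10 methyl), and the target is made in the open aldehyde–acid form drawn.

**Step 1**
Reactants: 1 5-bromo-2-methylpent-2-ene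
Product: 2 6-methylhept-5-en-1-yne
Conditions: LiC≡CH·H2NCH2CH2NH2, DMSO, 10 °C → rt
Reagents that add atoms: lithium acetylide–ethylenediamine complex [Li]C#C.NCCN
Why: SN2 alkylation of an acetylide by a primary bromide; no stereocentre is formed.

**Step 2**
Reactants: 2 6-methylhept-5-en-1-yne
Product: 4 (E)-1-iodo-2,6-dimethylhepta-1,5-diene, via alkenylalane 3 (not isolated)
Conditions: Me3Al, Cp2ZrCl2 (20 mol%), CH2Cl2, 0 °C → rt; then I2, THF, −30 → 0 °C
Reagents that add atoms: trimethylaluminium C[Al](C)C; iodine II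
Why: Zr‑catalysed syn‑carboalumination (Negishi) puts Me and Al cis, and iodination with retention fixes the (E)‑trisubstituted alkene.

**Step 3**
Reactants: 4 (E)-1-iodo-2,6-dimethylhepta-1,5-diene, 5 5-bromopent-2-yne
Product: 7 (E)-2,6-dimethyldodeca-2,6-dien-10-yne, via pent-3-ynylzinc bromide 6 (not isolated)
Conditions: 5, Zn dust, LiCl, THF, 40 °C; then 4, Pd(dppf)Cl2 (3 mol%), THF, 50 °C
Reagents that add atoms: none
Why: Negishi sp3–sp2 cross‑coupling proceeds with retention of the (E)‑geometry and leaves the internal alkyne untouched.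

**Step 4**
Reactants: 7 (E)-2,6-dimethyldodeca-2,6-dien-10-yne
Product: 8 1-[(1S,3aS,7aS)-4,4,7a-trimethyloctahydro-1H-inden-1-yl]ethan-1-one
Conditions: chiral confined imidodiphosphorimidate Brønsted acid (5 mol%), H2O (3 equiv), (CF3)3COH/CHCl3, −40 °C
Reagents that add atoms: water O
Why: Proposed new method: catalytic enantioselective proton‑initiated cyclization with alkyne termination, in which the confined chiral acid protonates the terminal trisubstituted alkene face‑selectively, the (E)‑alkene closes ring A through a chair transition state (setting C5‑H α and C10‑Me β, trans), the C10 cation is captured 5‑exo by the methyl alkyne and water quenches the linear vinyl cation to the methyl ketone; the closest known reaction types are chiral‑acid‑catalysed asymmetric polyene cyclizations with hydroxyl or aryl terminators and racemic Johnson‑type alkyne‑terminated cyclizations that give trans‑hydrindanyl methyl ketones.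

**Step 5**
Reactants: 8 1-[(1S,3aS,7aS)-4,4,7a-trimethyloctahydro-1H-inden-1-yl]ethan-1-one
Product: 10 1-[(1R,3aS,7aS)-1-hydroxy-4,4,7a-trimethyloctahydro-1H-inden-1-yl]ethan-1-one, via hydroperoxide 9 (not isolated)
Conditions: O2 (1 atm), t-BuOK, P(OEt)3, t-BuOH/THF, −20 °C
Reagents that add atoms: oxygen O=O
Why: Barton‑type enolate autoxidation, as in 17α‑hydroxylation of 20‑ketosteroids, oxygenates the tertiary α‑carbon from the α‑face (anti to the angular methyl) and the phosphite reduces the hydroperoxide.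

**Step 6**
Reactants: 10 1-[(1R,3aS,7aS)-1-hydroxy-4,4,7a-trimethyloctahydro-1H-inden-1-yl]ethan-1-one
Product: 12 (4aS,8aS)-2,5,5,8a-tetramethyl-4a,5,6,7,8,8a-hexahydronaphthalen-1(4H)-one, via ring-expanded ketol 11 (not isolated)
Conditions: KOH, MeOH, 65 °C; crude ketol then SOCl2, pyridine, CH2Cl2, 0 °C; TsOH (cat.) to conjugate any exocyclic isomer
Reagents that add atoms: none
Why: Key step, an α‑ketol (acyloin) rearrangement of the D‑homoannulation type: the alkoxide drives a 1,2‑shift of the ring CH2 (C7) from C9 to the acetyl carbon, expanding the cyclopentane to ring B with the ketone at C9 next to quaternary C10 (regiochemistry as in 17‑hydroxy‑20‑ketosteroids), and dehydration of the tertiary alcohol (either C8 epimer) gives the conjugated enone.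

**Step 7**
Reactants: 12 (4aS,8aS)-2,5,5,8a-tetramethyl-4a,5,6,7,8,8a-hexahydronaphthalen-1(4H)-one
Product: 13 (4aS,8aS)-2,5,5,8a-tetramethyl-4a,5,6,7,8,8a-hexahydronaphthalen-1-yl trifluoromethanesulfonate
Conditions: KHMDS, THF, −78 °C; PhNTf2, −78 → 0 °C
Reagents that add atoms: N-phenyl-bis(trifluoromethanesulfonimide) O=S(=O)(N(c1ccccc1)S(=O)(=O)C(F)(F)F)C(F)(F)F
Why: With C10 quaternary there is no α′‑hydrogen, so only γ‑deprotonation at C6 is possible and O‑sulfonylation gives the homoannular 6,8‑dienyl triflate.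

**Step 8**
Reactants: 13 (4aS,8aS)-2,5,5,8a-tetramethyl-4a,5,6,7,8,8a-hexahydronaphthalen-1-yl trifluoromethanesulfonate
Product: 14 2-(trimethylsilyl)ethyl (4aS,8aS)-2,5,5,8a-tetramethyl-4a,5,6,7,8,8a-hexahydronaphthalene-1-carboxylate
Conditions: Pd(OAc)2 (5 mol%), dppf, CO (1 atm), Me3SiCH2CH2OH, Et3N, DMF, 60 °C
Reagents that add atoms: carbon monoxide [C-]#[O+]; 2-(trimethylsilyl)ethanol C[Si](C)(C)CCO
Why: Pd‑catalysed alkoxycarbonylation of the vinyl triflate installs C11 as a fluoride‑cleavable ester.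

**Step 9**
Reactants: 14 2-(trimethylsilyl)ethyl (4aS,8aS)-2,5,5,8a-tetramethyl-4a,5,6,7,8,8a-hexahydronaphthalene-1-carboxylate
Product: 16 2-(trimethylsilyl)ethyl 9α-hydroxy-6-oxodrim-7-en-11-oate, via endoperoxide 15 (not isolated)
Conditions: O2, hν, tetraphenylporphyrin (cat.), CH2Cl2, −20 °C; then Et3N (cat.), rt
Reagents that add atoms: oxygen O=O
Why: Singlet oxygen adds [4+2] across C6/C9 of the cisoid diene from the α‑face (anti to the axial C10 and C4 β‑methyls, as with steroidal 5,7‑dienes), and Kornblum–DeLaMare rearrangement (only C6 bears H) gives the C6 ketone and sets the 9α‑OH/9β‑ester centre.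

**Step 10**
Reactants: 16 2-(trimethylsilyl)ethyl 9α-hydroxy-6-oxodrim-7-en-11-oate
Product: 17 2-(trimethylsilyl)ethyl 6β,9α-dihydroxydrim-7-en-11-oate
Conditions: NaBH4, CeCl3·7H2O, MeOH, −40 °C
Reagents that add atoms: none
Why: Luche 1,2‑reduction; hydride attacks the enone from the less hindered α‑face and sets the axial 6β‑alcohol.

**Step 11**
Reactants: 18 (2E,4E)-hexa-2,4-dienal, 19 malonic acid
Product: 21 (2E,4E,6E)-octa-2,4,6-trienoic acid, via hexadienylidenemalonic acid 20 (not isolated)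
Conditions: pyridine, piperidine (cat.), 90 °C
Reagents that add atoms: none
Why: Knoevenagel–Doebner condensation with in situ decarboxylation gives the (E)‑configured acid.

**Step 12**
Reactants: 17 2-(trimethylsilyl)ethyl 6β,9α-dihydroxydrim-7-en-11-oate, 21 (2E,4E,6E)-octa-2,4,6-trienoic acid
Product: 23 2-(trimethylsilyl)ethyl 9α-hydroxy-6β-[(2E,4E,6E)-octa-2,4,6-trienoyloxy]drim-7-en-11-oate, via mixed anhydride 22 (not isolated)
Conditions: 21, 2,4,6-Cl3C6H2COCl, Et3N, THF, rt; then 17, DMAP (cat.), PhMe, 40 °C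
Reagents that add atoms: none
Why: Yamaguchi esterification acylates the secondary allylic alcohol only; the tertiary 9‑OH is inert and no stereocentre is touched.

**Step 13**
Reactants: 23 2-(trimethylsilyl)ethyl 9α-hydroxy-6β-[(2E,4E,6E)-octa-2,4,6-trienoyloxy]drim-7-en-11-oate
Product: 24 2-(trimethylsilyl)ethyl 9α-hydroxy-6β-[(2E,4E,6E)-octa-2,4,6-trienoyloxy]-12-oxodrim-7-en-11-oate
Conditions: SeO2, 1,4-dioxane, 80 °C
Reagents that add atoms: selenium dioxide O=[Se]=O
Why: SeO2 allylic oxidation attacks the only C–H on the more substituted alkene terminus (the C12 methyl; C9 has no H) of the electron‑richest alkene and gives the enal.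

**Step 14**
Reactants: 24 2-(trimethylsilyl)ethyl 9α-hydroxy-6β-[(2E,4E,6E)-octa-2,4,6-trienoyloxy]-12-oxodrim-7-en-11-oate
Product: 25 ustusoic acid B
Conditions: TBAF, THF, 0 °C; aq. NH4Cl
Reagents that add atoms: none
Why: Fluoride‑induced β‑elimination of the 2‑silylethyl ester frees the hindered acid without hydrolytic conditions that would endanger the trienoate or the enal.

**Compound list**
1 | 5-bromo-2-methylpent-2-ene | CC(C)=CCCBr | starting material
2 | 6-methylhept-5-en-1-yne | CC(C)=CCCC#C | intermediate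
3 | (E)-(2,6-dimethylhepta-1,5-dien-1-yl)dimethylalumane | C[Al](C)/C=C(\C)CCC=C(C)C | intermediate
4 | (E)-1-iodo-2,6-dimethylhepta-1,5-diene | I/C=C(\C)CCC=C(C)C | intermediate
5 | 5-bromopent-2-yne | CC#CCCBr | starting material
6 | pent-3-ynylzinc bromide | CC#CCC[Zn]Br | intermediate
7 | (E)-2,6-dimethyldodeca-2,6-dien-10-yne | CC#CCC/C=C(\C)CCC=C(C)C | intermediate
8 | 1-[(1S,3aS,7aS)-4,4,7a-trimethyloctahydro-1H-inden-1-yl]ethan-1-one | CC(=O)[C@H]1CC[C@H]2C(C)(C)CCC[C@]12C | intermediate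
9 | 1-[(1R,3aS,7aS)-1-hydroperoxy-4,4,7a-trimethyloctahydro-1H-inden-1-yl]ethan-1-one | CC(=O)[C@@]1(OO)CC[C@H]2C(C)(C)CCC[C@]12C | intermediate
10 | 1-[(1R,3aS,7aS)-1-hydroxy-4,4,7a-trimethyloctahydro-1H-inden-1-yl]ethan-1-one | CC(=O)[C@@]1(O)CC[C@H]2C(C)(C)CCC[C@]12C | intermediate
11 | (2S,4aS,8aS)-2-hydroxy-2,5,5,8a-tetramethyloctahydronaphthalen-1(2H)-one (8β-OH epimer drawn) | C[C@]1(O)CC[C@H]2C(C)(C)CCC[C@]2(C)C1=O | intermediate
12 | (4aS,8aS)-2,5,5,8a-tetramethyl-4a,5,6,7,8,8a-hexahydronaphthalen-1(4H)-one | CC1=CC[C@H]2C(C)(C)CCC[C@]2(C)C1=O | intermediate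
13 | (4aS,8aS)-2,5,5,8a-tetramethyl-4a,5,6,7,8,8a-hexahydronaphthalen-1-yl trifluoromethanesulfonate | CC1=C(OS(=O)(=O)C(F)(F)F)[C@@]2(C)CCCC(C)(C)[C@@H]2C=C1 | intermediate
14 | 2-(trimethylsilyl)ethyl (4aS,8aS)-2,5,5,8a-tetramethyl-4a,5,6,7,8,8a-hexahydronaphthalene-1-carboxylate (drima-6,8-dien-11-oate) | CC1=C(C(=O)OCC[Si](C)(C)C)[C@@]2(C)CCCC(C)(C)[C@@H]2C=C1 | intermediate
15 | 2-(trimethylsilyl)ethyl 6α,9α-epidioxydrim-7-en-11-oate | CC1=C[C@@H]2OO[C@@]1(C(=O)OCC[Si](C)(C)C)[C@@]3(C)CCCC(C)(C)[C@H]23 | intermediate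
16 | 2-(trimethylsilyl)ethyl 9α-hydroxy-6-oxodrim-7-en-11-oate | O=C1C=C(C)[C@](O)(C(=O)OCC[Si](C)(C)C)[C@@]2(C)CCCC(C)(C)[C@H]12 | intermediate
17 | 2-(trimethylsilyl)ethyl 6β,9α-dihydroxydrim-7-en-11-oate | O[C@@H]1C=C(C)[C@](O)(C(=O)OCC[Si](C)(C)C)[C@@]2(C)CCCC(C)(C)[C@H]12 | intermediate
18 | (2E,4E)-hexa-2,4-dienal | C/C=C/C=C/C=O | starting material
19 | malonic acid | OC(=O)CC(=O)O | starting material
20 | 2-[(2E,4E)-hexa-2,4-dien-1-ylidene]propanedioic acid | C/C=C/C=C/C=C(C(=O)O)C(=O)O | intermediate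
21 | (2E,4E,6E)-octa-2,4,6-trienoic acid | C/C=C/C=C/C=C/C(=O)O | intermediate
22 | (2E,4E,6E)-octa-2,4,6-trienoic 2,4,6-trichlorobenzoic anhydride | C/C=C/C=C/C=C/C(=O)OC(=O)c1c(Cl)cc(Cl)cc1Cl | intermediate
23 | 2-(trimethylsilyl)ethyl 9α-hydroxy-6β-[(2E,4E,6E)-octa-2,4,6-trienoyloxy]drim-7-en-11-oate | C/C=C/C=C/C=C/C(=O)O[C@@H]1C=C(C)[C@](O)(C(=O)OCC[Si](C)(C)C)[C@@]2(C)CCCC(C)(C)[C@H]12 | intermediate
24 | 2-(trimethylsilyl)ethyl 9α-hydroxy-6β-[(2E,4E,6E)-octa-2,4,6-trienoyloxy]-12-oxodrim-7-en-11-oate | C/C=C/C=C/C=C/C(=O)O[C@@H]1C=C(C=O)[C@](O)(C(=O)OCC[Si](C)(C)C)[C@@]2(C)CCCC(C)(C)[C@H]12 | intermediate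
25 | ustusoic acid B | C/C=C/C=C/C=C/C(=O)O[C@@H]1C=C(C=O)[C@](O)(C(=O)O)[C@@]2(C)CCCC(C)(C)[C@H]12 | target

**Count:** 14 steps in total; longest linear sequence 13 (steps 1–10 and 12–14; step 11 is the side branch).

**Steps most likely to fail and fallbacks**

Step 4 (the proposed new cyclization; risk: low ee, or partial or alkyne‑first protonation). The fallback sets out from 7 and returns at 8 using known chemistry. Cyclize 7 racemically under Johnson conditions (CF3CO2H in a chlorinated solvent at low temperature, aqueous basic work‑up) to the racemic methyl ketone F1. Reduce with NaBH4 to the racemic carbinol F2 (Felkin product, as for 20‑ketosteroids). Resolve by lipase‑catalysed acetylation (Amano PS, vinyl acetate), which converts the (R)‑carbinol of the wanted series into the acetate F3. Separate, methanolyse (K2CO3, MeOH) to the single‑enantiomer alcohol F4, and oxidize (Dess–Martin) to 8.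

Step 9 (the ester‑deactivated, hindered diene may undergo ene reactions or react slowly with singlet oxygen). The fallback sets out from 14 and returns at 16. Epoxidize the distal, more electron‑rich C6=C7 bond with mCPBA from the α‑face to the vinyl epoxide F5. Rearrange with BF3·OEt2 (Meinwald, hydride shift to the allylic cation) to the β,γ‑unsaturated 6‑ketone F6. γ‑Oxygenate by base‑mediated autoxidation (O2, t‑BuOK, P(OEt)3), as for Δ5‑3‑ketosteroids, which delivers oxygen to C9 from the α‑face and gives 16.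

Step 13 (SeO2 may also attack the trienoate terminus or react sluggishly). The fallback sets out from 16 and returns at 24, oxidizing C12 before the side chain is present. Treat 16 with SeO2 in dioxane (γ‑methyl of an enone) to give the keto‑aldehyde F7. Reduce both carbonyls with NaBH4/CeCl3 to the 6β,12‑diol F8. Oxidize only the primary allylic alcohol with TEMPO/PhI(OAc)2 to the hydroxy‑enal F9. Acylate F9 with 21 under the Yamaguchi conditions of step 12 to reach 24.

**Further compounds**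
F1 | step 4 | racemic 1-[(1S*,3aS*,7aS*)-4,4,7a-trimethyloctahydro-1H-inden-1-yl]ethan-1-one | CC(=O)[C@H]1CC[C@H]2C(C)(C)CCC[C@]12C.CC(=O)[C@@H]1CC[C@@H]2C(C)(C)CCC[C@@]12C
F2 | step 4 | racemic (1R*)-1-[(1S*,3aS*,7aS*)-4,4,7a-trimethyloctahydro-1H-inden-1-yl]ethan-1-ol | C[C@@H](O)[C@H]1CC[C@H]2C(C)(C)CCC[C@]12C.C[C@H](O)[C@@H]1CC[C@@H]2C(C)(C)CCC[C@@]12C
F3 | step 4 | (1R)-1-[(1S,3aS,7aS)-4,4,7a-trimethyloctahydro-1H-inden-1-yl]ethyl acetate | C[C@@H](OC(C)=O)[C@H]1CC[C@H]2C(C)(C)CCC[C@]12C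
F4 | step 4 | (1R)-1-[(1S,3aS,7aS)-4,4,7a-trimethyloctahydro-1H-inden-1-yl]ethan-1-ol | C[C@@H](O)[C@H]1CC[C@H]2C(C)(C)CCC[C@]12C
F5 | step 9 | 2-(trimethylsilyl)ethyl 6α,7α-epoxydrim-8-en-11-oate | CC1=C(C(=O)OCC[Si](C)(C)C)[C@@]2(C)CCCC(C)(C)[C@@H]2[C@H]3O[C@@H]13
F6 | step 9 | 2-(trimethylsilyl)ethyl 6-oxodrim-8-en-11-oate | CC1=C(C(=O)OCC[Si](C)(C)C)[C@@]2(C)CCCC(C)(C)[C@@H]2C(=O)C1
F7 | step 13 | 2-(trimethylsilyl)ethyl 9α-hydroxy-6,12-dioxodrim-7-en-11-oate | O=C1C=C(C=O)[C@](O)(C(=O)OCC[Si](C)(C)C)[C@@]2(C)CCCC(C)(C)[C@H]12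
F8 | step 13 | 2-(trimethylsilyl)ethyl 6β,9α,12-trihydroxydrim-7-en-11-oate | O[C@@H]1C=C(CO)[C@](O)(C(=O)OCC[Si](C)(C)C)[C@@]2(C)CCCC(C)(C)[C@H]12
F9 | step 13 | 2-(trimethylsilyl)ethyl 6β,9α-dihydroxy-12-oxodrim-7-en-11-oate | O[C@@H]1C=C(C=O)[C@](O)(C(=O)OCC[Si](C)(C)C)[C@@]2(C)CCCC(C)(C)[C@H]12
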